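**Plan**

- Retrosynthesis: cut first the two aryl–prenyl bonds (C8 of ring A, C3′ of ring B), then H2 across C3=C4, then the pyran ring (ring C) at C2–C3 and C4–C4a in one cut. This leaves a ring-A aryl ether that carries only C2 and a ring-B 2-methoxyvinyl arene that carries C3 and C4.
- Enabling feature: O1 is an aryl ether oxygen bound to a CH2 (C2), and its ortho carbon C4a is unsubstituted and para to the C7 oxygen, so the cation C2H2=O1(+) together with C8a=C4a is a four-atom 2-oxa-diene. C4 is a plain CH2 in the target and can carry a methoxy group for a time; this makes C3, the carbon bearing ring B, the nucleophilic alkene carbon and puts ring B on C3 instead of C4.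
- Forward: rings A and B are bought as benzyl-protected resorcinol derivatives and given one carbon each (steps 1, 2). Ring C is closed between them (step 3), methanol is lost to the 2H-chromene, the alkene is hydrogenated, benzyl is exchanged for MOM, both prenyl groups enter by a twofold ortho-metalation, and the MOM groups are removed.
- Stereochemistry: C3 is the only stereocenter. It is set as R by catalyst-controlled asymmetric hydrogenation of C3=C4 (step 5); the stereocenters made in step 3 are uncontrolled and are erased in step 4.

Key step: step 3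

Assumption: the (S)-configured P,N ligand of the iridium catalyst in step 5 is taken to deliver H2 to the alkene face that gives (R)-9; if the sense proves opposite, the (R)-ligand is used with no other change.

Step 1
Reactants: 1 3-(benzyloxy)phenol
Product: 2 [3-(benzyloxy)phenoxy]methyl acetate
Conditions: BrCH2OAc (1.5 equiv), Ag2O (1.0 equiv), 4 Å MS, MeCN, 23 °C
Reagents that add atoms: bromomethyl acetate, CC(=O)OCBr
Why: Williamson-type O-alkylation of the phenol by the α-bromo ester, promoted by Ag2O as halide acceptor and mild base, should give the acyloxymethyl (α-acetoxy) ether without acyl transfer to the phenol.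

Step 2
Reactants: 3 2,4-bis(benzyloxy)benzaldehyde
Product: 4 2,4-bis(benzyloxy)-1-(2-methoxyethenyl)benzene (E/Z mixture)
Conditions: Ph3P(CH2OMe)Cl (1.5 equiv), KOtBu (1.5 equiv), THF, 0 → 23 °C
Reagents that add atoms: (methoxymethyl)triphenylphosphonium chloride, COC[P+](c1ccccc1)(c1ccccc1)c1ccccc1.[Cl-]
Why: Wittig methoxymethylenation of the aryl aldehyde should give the enol ether, whose E/Z mixture is used as such because both isomers end in the same alkene after step 4.

Step 3
Reactants: 2 [3-(benzyloxy)phenoxy]methyl acetate; 4 2,4-bis(benzyloxy)-1-(2-methoxyethenyl)benzene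
Product: 7 7-(benzyloxy)-3-[2,4-bis(benzyloxy)phenyl]-4-methoxychroman (racemic cis/trans mixture), via aryloxymethyl oxocarbenium triflate 5 (not isolated), via open-chain methoxycarbenium triflate 6 (not isolated)
Conditions: 4 (1.3 equiv), 2,6-di-tert-butyl-4-methylpyridine (1.5 equiv), TMSOTf (1.2 equiv), CH2Cl2, −78 → −40 °C; Et3N quench
Reagents that add atoms: none
Why: Proposed new method: TMSOTf ionises the α-acetoxy ether 2 to the aryloxymethyl oxocarbenium ion 5, a cationic 2-oxa-diene (C2=O1(+)–C8a=C4a); enol ether 4 attacks its CH2 terminus with the carbon that bears ring B (C2–C3 bond), and the methoxycarbenium ion 6 so formed is captured by ring A at the carbon para to the benzyloxy group (C4–C4a bond), after which the hindered pyridine takes up the proton. The closest known reaction types are the oxa-Povarov annulation of aryl oxocarbenium ions with alkenes to chromans, the Povarov reaction of N-aryliminium ions with enol ethers (4-alkoxy product, same polarity pattern) and the ionisation of α-acetoxy ethers by silyl triflates for Prins-type C–C bond formation; new here are the CH2-only oxocarbenium ion and the use of a β-aryl enol ether to place the aryl group on C3. Ring C closes in a stepwise polar [4+2] sense, the second bond by a six-membered Friedel–Crafts closure that is 6-exo-trig with respect to the C4=O(+) bond. C3 and C4 become stereocenters without control (racemic, both diastereomers), which is accepted because step 4 removes the C4 methoxy group and step 5 resets C3. The step needs (a) the right polarity at the alkene, secured by the methoxy group, a stronger donor than ring B, so that the carbon bearing ring B is nucleophilic (the same carbon is protonated when such enol ethers are hydrolysed to arylacetaldehydes), whereas a plain styrene would give the 4-aryl isomer; (b) closure at C4a and not at the carbon between the two oxygens, secured by the para-benzyloxy donor and by sterics; and (c) capture of 5 by the enol ether and not by the arenes, secured by the higher nucleophilicity of the enol ether, its slight excess and the low temperature.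

Step 4
Reactants: 7 7-(benzyloxy)-3-[2,4-bis(benzyloxy)phenyl]-4-methoxychroman
Product: 8 7-(benzyloxy)-3-[2,4-bis(benzyloxy)phenyl]-2H-chromene
Conditions: TsOH·H2O (10 mol %), toluene, 80 °C
Reagents that add atoms: none
Why: Acid-catalysed E1 elimination of methanol through the C4 benzylic cation, which O1 and the C7 oxygen of ring A stabilise, should give the conjugated C3=C4 bond from both diastereomers of 7, as in the known dehydration of isoflavan-4-ols to isoflav-3-enes.

Step 5
Reactants: 8 7-(benzyloxy)-3-[2,4-bis(benzyloxy)phenyl]-2H-chromene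
Product: 9 (3R)-7-(benzyloxy)-3-[2,4-bis(benzyloxy)phenyl]chroman
Conditions: H2 (50 bar), [Ir(cod)(L)][B(C6H3(CF3)2)4] (2 mol %; L = (S)-4-tert-butyl-2-[2-(diphenylphosphanyl)phenyl]-4,5-dihydrooxazole), CH2Cl2, 25 °C
Reagents that add atoms: none
Why: Iridium/P,N-ligand-catalysed asymmetric hydrogenation of an unfunctionalised trisubstituted aryl alkene, a reaction type known for 3-aryl-2H-chromenes, should add H2 to one alkene face under control of the chiral ligand and so set C3 as R, while benzyl ethers and arenes stay untouched.

Step 6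
Reactants: 9 (3R)-7-(benzyloxy)-3-[2,4-bis(benzyloxy)phenyl]chroman
Product: 10 (3R)-3-(2,4-dihydroxyphenyl)chroman-7-ol
Conditions: H2 (1 bar), Pd/C (10 wt %), EtOAc–MeOH, 23 °C
Reagents that add atoms: none
Why: Palladium-catalysed hydrogenolysis should cleave the three benzyl aryl ethers, while the chroman ring (O1–C2 is not benzylic) and the C3 stereocenter, which has no leaving group next to it, are left as they are.

Step 7
Reactants: 10 (3R)-3-(2,4-dihydroxyphenyl)chroman-7-ol
Product: 11 (3R)-7-(methoxymethoxy)-3-[2,4-bis(methoxymethoxy)phenyl]chroman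
Conditions: MOMCl (4.5 equiv), i-Pr2NEt (6 equiv), CH2Cl2, 0 → 40 °C
Reagents that add atoms: chloromethyl methyl ether, COCCl
Why: O-Alkylation of the three phenols with the α-chloro ether (Williamson-type etherification) should give the tris-MOM ether, chosen because MOM groups direct the metalation of step 8 and leave under mild acid.

Step 8
Reactants: 11 (3R)-7-(methoxymethoxy)-3-[2,4-bis(methoxymethoxy)phenyl]chroman
Product: 13 (3R)-7-(methoxymethoxy)-8-(3-methylbut-2-enyl)-3-[2,4-bis(methoxymethoxy)-3-(3-methylbut-2-enyl)phenyl]chroman, via C8/C3′-dilithio species 12 (not isolated)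
Conditions: n-BuLi (2.6 equiv), TMEDA (2.6 equiv), THF, −20 → 0 °C; then CuBr·SMe2 (20 mol %), prenyl bromide (3 equiv), −78 → 0 °C
Reagents that add atoms: 1-bromo-3-methylbut-2-ene (prenyl bromide), CC(C)=CCBr
Why: Twofold directed ortho-metalation should take place at the one C–H of each ring that lies between two oxygen substituents (C3′ between two OMOM groups, C8 between O1 and OMOM), and copper-catalysed allylic substitution at the primary carbon of prenyl bromide then forms both aryl–prenyl bonds, the non-activated tertiary C3–H being left alone.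

Step 9
Reactants: 13 (3R)-7-(methoxymethoxy)-8-(3-methylbut-2-enyl)-3-[2,4-bis(methoxymethoxy)-3-(3-methylbut-2-enyl)phenyl]chroman
Product: 14 kanzonol X, (3R)-3-[2,4-dihydroxy-3-(3-methylbut-2-enyl)phenyl]-8-(3-methylbut-2-enyl)chroman-7-ol
Conditions: HCl (3 M aq), MeOH, 40 °C
Reagents that add atoms: none
Why: Acid-catalysed acetal cleavage (transacetalisation to methanol) should remove the three MOM groups, dilute acid and mild warming being chosen so that the ortho-prenyl phenols do not cyclise to 2,2-dimethylchromans and C3 is not touched.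

**Compound list**

1 | 3-(benzyloxy)phenol | Oc1cccc(OCc2ccccc2)c1 | starting material
2 | [3-(benzyloxy)phenoxy]methyl acetate | CC(=O)OCOc1cccc(OCc2ccccc2)c1 | intermediate
3 | 2,4-bis(benzyloxy)benzaldehyde | O=Cc1ccc(OCc2ccccc2)cc1OCc1ccccc1 | starting material
4 | 2,4-bis(benzyloxy)-1-(2-methoxyethenyl)benzene (E/Z mixture) | COC=Cc1ccc(OCc2ccccc2)cc1OCc1ccccc1 | intermediate
5 | [3-(benzyloxy)phenoxy]methylium (aryloxymethyl oxocarbenium) triflate, not isolated | C=[O+]c1cccc(OCc2ccccc2)c1.[O-]S(=O)(=O)C(F)(F)F | intermediate
6 | open-chain methoxycarbenium triflate, O-methyl oxocarbenium ion of 2-[2,4-bis(benzyloxy)phenyl]-3-[3-(benzyloxy)phenoxy]propanal (racemic), not isolated | C[O+]=CC(COc1cccc(OCc2ccccc2)c1)c1ccc(OCc2ccccc2)cc1OCc1ccccc1.[O-]S(=O)(=O)C(F)(F)F | intermediate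
7 | 7-(benzyloxy)-3-[2,4-bis(benzyloxy)phenyl]-4-methoxychroman (racemic cis/trans mixture) | COC1c2ccc(OCc3ccccc3)cc2OCC1c1ccc(OCc2ccccc2)cc1OCc1ccccc1 | intermediate
8 | 7-(benzyloxy)-3-[2,4-bis(benzyloxy)phenyl]-2H-chromene | C1(c2ccc(OCc3ccccc3)cc2OCc2ccccc2)=Cc2ccc(OCc3ccccc3)cc2OC1 | intermediate
9 | (3R)-7-(benzyloxy)-3-[2,4-bis(benzyloxy)phenyl]chroman | C(c1ccccc1)Oc1ccc([C@@H]2COc3cc(OCc4ccccc4)ccc3C2)c(OCc2ccccc2)c1 | intermediate
10 | (3R)-3-(2,4-dihydroxyphenyl)chroman-7-ol | Oc1ccc([C@@H]2COc3cc(O)ccc3C2)c(O)c1 | intermediate
11 | (3R)-7-(methoxymethoxy)-3-[2,4-bis(methoxymethoxy)phenyl]chroman | COCOc1ccc([C@@H]2COc3cc(OCOC)ccc3C2)c(OCOC)c1 | intermediate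
12 | C8/C3′-dilithio derivative of 11, not isolated | COCOc1ccc([C@@H]2COc3c([Li])c(OCOC)ccc3C2)c(OCOC)c1[Li] | intermediate
13 | (3R)-7-(methoxymethoxy)-8-(3-methylbut-2-enyl)-3-[2,4-bis(methoxymethoxy)-3-(3-methylbut-2-enyl)phenyl]chroman | COCOc1ccc([C@@H]2COc3c(CC=C(C)C)c(OCOC)ccc3C2)c(OCOC)c1CC=C(C)C | intermediate
14 | kanzonol X, (3R)-3-[2,4-dihydroxy-3-(3-methylbut-2-enyl)phenyl]-8-(3-methylbut-2-enyl)chroman-7-ol | CC(C)=CCc1c(O)ccc([C@@H]2COc3c(ccc(O)c3CC=C(C)C)C2)c1O | target

**Count and risks**

Total step count: 9. Longest linear sequence: 8 steps (step 1 or step 2, then steps 3 to 9).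

The three steps most likely to fail:

Step 3 (proposed new method). What may go wrong: the aryloxymethyl cation is consumed by Friedel–Crafts attack on the benzyloxy-arenes, the enol ether oligomerises, or the first C–C bond forms at the wrong alkene carbon. The fallback uses known chemistry, sets out from 1 and comes back at 8. Compound 1 is O-alkylated with 3-chloropropanoic acid (NaOH, H2O, reflux) to 3-[3-(benzyloxy)phenoxy]propanoic acid F1. Trifluoroacetic anhydride (CH2Cl2, 0 → 23 °C) turns it into the mixed anhydride 3-[3-(benzyloxy)phenoxy]propanoic trifluoroacetic anhydride F2, which acylates ring A para to the benzyloxy group and gives 7-(benzyloxy)chroman-4-one F3. Palladium-catalysed ketone α-arylation with 1-bromo-2,4-bis(benzyloxy)benzene (Pd2(dba)3, XPhos, NaOtBu, toluene, 80 °C) gives 7-(benzyloxy)-3-[2,4-bis(benzyloxy)phenyl]chroman-4-one F4. NaBH4 (THF–MeOH, 0 °C) reduces the ketone to 7-(benzyloxy)-3-[2,4-bis(benzyloxy)phenyl]chroman-4-ol F5, and TsOH-catalysed dehydration (toluene, 80 °C) gives 8, where the route goes on with step 5.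

Step 8. What may go wrong: loss of regiocontrol in the allylic substitution (attack at the γ-carbon of prenyl bromide, which gives 1,1-dimethylallyl isomers) and slow alkylation of the hindered diaryl-metal. The fallback sets out from 11 and comes back at 13. The dilithio species 12 is made as in step 8, transmetalated with CuBr·SMe2 and quenched with allyl bromide, for which attack at either end gives the same product, to give (3R)-8-allyl-3-[3-allyl-2,4-bis(methoxymethoxy)phenyl]-7-(methoxymethoxy)chroman F6. Olefin cross-metathesis with 2-methylbut-2-ene (second-generation Grubbs catalyst RuCl2(=CHPh)(PCy3)(H2IMes), CH2Cl2, 40 °C) turns both allyl groups into prenyl groups and gives 13.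

Step 5. What may go wrong: poor facial selectivity or slow turnover, because the ortho-benzyloxy group twists ring B out of the plane of the alkene. The fallback sets out from 8 and comes back at 10. Asymmetric hydroboration with monoisopinocampheylborane (THF, −25 °C; then NaOH, H2O2; the antipode of the borane that adds to the face giving 3R) delivers H to C3 and boron to C4 on the same face and gives, after oxidation, (3R,4S)-7-(benzyloxy)-3-[2,4-bis(benzyloxy)phenyl]chroman-4-ol F7. Hydrogenolysis over Pd/C (H2, EtOAc–MeOH, trace AcOH) removes the benzylic C4 hydroxyl group and the three benzyl groups in one operation and gives triol 10.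

**Further compounds**

F1 | step 3 | 3-[3-(benzyloxy)phenoxy]propanoic acid | OC(=O)CCOc1cccc(OCc2ccccc2)c1
F2 | step 3 | 3-[3-(benzyloxy)phenoxy]propanoic trifluoroacetic anhydride | O=C(CCOc1cccc(OCc2ccccc2)c1)OC(=O)C(F)(F)F
F3 | step 3 | 7-(benzyloxy)chroman-4-one | O=C1CCOc2cc(OCc3ccccc3)ccc12
F4 | step 3 | 7-(benzyloxy)-3-[2,4-bis(benzyloxy)phenyl]chroman-4-one (racemic) | O=C1c2ccc(OCc3ccccc3)cc2OCC1c1ccc(OCc2ccccc2)cc1OCc1ccccc1
F5 | step 3 | 7-(benzyloxy)-3-[2,4-bis(benzyloxy)phenyl]chroman-4-ol (racemic cis/trans mixture) | OC1c2ccc(OCc3ccccc3)cc2OCC1c1ccc(OCc2ccccc2)cc1OCc1ccccc1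
F6 | step 8 | (3R)-8-allyl-3-[3-allyl-2,4-bis(methoxymethoxy)phenyl]-7-(methoxymethoxy)chroman | COCOc1ccc([C@@H]2COc3c(CC=C)c(OCOC)ccc3C2)c(OCOC)c1CC=C
F7 | step 5 | (3R,4S)-7-(benzyloxy)-3-[2,4-bis(benzyloxy)phenyl]chroman-4-ol | C(c1ccccc1)Oc1ccc([C@@H]2COc3cc(OCc4ccccc4)ccc3[C@H]2O)c(OCc2ccccc2)c1
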